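Ring B is cut at C1'–C6'. Its α-hydroxy ketone (C6' carbinol beside the C1' ketone) is the product of an intramolecular crossed benzoin reaction, and its cis acyl enaminone (C4' acyl, C5' NH2) is a ring-opened isoxazole. One carbene-catalysed step therefore closes ring B and sets C6' on keto-aldehyde 12, a 3-acetyl-5-sec-butylisoxazole carrying a ketal-masked 3-oxopropyl chain at C4. Loss of methanol, N–O cleavage and aminomethylation then give an electrophile at C2' that is joined through its methylene to C5 of ring A, a quinol ester built from (S)-lactic acid by self-regeneration of the stereocentre.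

Key step: step 7

Remarks and assumptions
- Atom labels: ring B is C1' (ketone), C2' (bridge carbon), C3' (OMe), C4' (acyl), C5' (NH2), C6' (carbinol). Ring A is C1 (acyloxy carbinol), C2 (enone C=O), C3 (vinylic CH), C4 (OMe), C5 (bridge carbon), C6 (ketone).
- Assumption: the (5aR,10bS) antipode of the aminoindanol-derived triazolium salt is taken to deliver the (R)-carbinol at C6'. Both antipodes are accessible, so the other is used if the sense is reversed.
- Assumption: 25 and 27 are vinylogous acids and are drawn as one of two rapidly equilibrating tautomers.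

Step 1
Reactants: 1 methacrolein
Product: 2 (E)-2-methylprop-2-enal oxime
Conditions: NH2OH·HCl, NaOAc, EtOH/H2O, 0 °C → rt
Reagents that add atoms: hydroxylamine (as hydrochloride), NO
Why: Oxime condensation of the aldehyde under buffered conditions, which should outrun conjugate addition to the α-substituted enal; no stereocentre is formed.

Step 2
Reactants: 3 (R)-2-methylbutanoic acid
Product: 5 (4R)-N-methoxy-N,4-dimethyl-3-oxohexanamide, via acyl Meldrum's acid 4 (not isolated)
Conditions: Meldrum's acid, DCC, DMAP, CH2Cl2, 0 °C → rt; then MeNH(OMe)·HCl, Et3N, toluene, 80 °C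
Reagents that add atoms: Meldrum's acid, CC1(C)OC(=O)CC(=O)O1; N,O-dimethylhydroxylamine (as hydrochloride), CNOC
Why: Carbodiimide C-acylation of Meldrum's acid followed by aminolysis through the acylketene (loss of acetone and CO2) is a standard route to β-keto amides that never enolises the α-stereocentre of 3.

Step 3
Reactants: 2 (E)-2-methylprop-2-enal oxime; 5 (4R)-N-methoxy-N,4-dimethyl-3-oxohexanamide
Product: 8 5-[(2R)-butan-2-yl]-N-methoxy-N-methyl-3-(prop-1-en-2-yl)-1,2-oxazole-4-carboxamide, via hydroximoyl chloride 6 (not isolated), via nitrile oxide 7 (not isolated)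
Conditions: NCS, DMF, rt; then 5, Et3N, EtOH, 0 °C → rt
Reagents that add atoms: none
Why: Classical nitrile oxide/1,3-dicarbonyl isoxazole synthesis: the enolised β-keto amide attacks the nitrile oxide carbon and the oxime oxygen cyclodehydrates onto the ketone, which should place the sec-butyl group at C5 and the amide at C4 regiospecifically, the mild amine base leaving the stereocentre alone.

Step 4
Reactants: 8 5-[(2R)-butan-2-yl]-N-methoxy-N-methyl-3-(prop-1-en-2-yl)-1,2-oxazole-4-carboxamide
Product: 9 1-{5-[(2R)-butan-2-yl]-3-(prop-1-en-2-yl)-1,2-oxazol-4-yl}but-3-en-1-one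
Conditions: C3H5MgBr (allylmagnesium bromide), THF, −78 °C; cold aq. NH4Cl
Reagents that add atoms: allylmagnesium bromide, C=CC[Mg]Br
Why: Weinreb ketone synthesis: the chelated tetrahedral adduct stops at mono-addition and a cold buffered quench should keep the β,γ-alkene out of conjugation.

Step 5
Reactants: 9 1-{5-[(2R)-butan-2-yl]-3-(prop-1-en-2-yl)-1,2-oxazol-4-yl}but-3-en-1-one
Product: 10 5-[(2R)-butan-2-yl]-4-(1,1-dimethoxybut-3-en-1-yl)-3-(prop-1-en-2-yl)-1,2-oxazole
Conditions: MeOSiMe3, Me3SiOTf (cat.), CH2Cl2, −78 → −20 °C; pyridine quench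
Reagents that add atoms: methoxytrimethylsilane, CO[Si](C)(C)C
Why: Aprotic silyl triflate-catalysed ketalisation with the silyl ether of methanol should convert the hindered heteroaryl ketone into its dimethyl ketal without acid-induced migration of the β,γ-double bond.

Step 6
Reactants: 10 5-[(2R)-butan-2-yl]-4-(1,1-dimethoxybut-3-en-1-yl)-3-(prop-1-en-2-yl)-1,2-oxazole
Product: 12 3-{3-acetyl-5-[(2R)-butan-2-yl]-1,2-oxazol-4-yl}-3,3-dimethoxypropanal, via bis-ozonide 11 (not isolated)
Conditions: O3, CH2Cl2, −78 °C; then PPh3, −78 °C → rt; used at once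
Reagents that add atoms: ozone, [O-][O+]=O
Why: Ozonolysis with neutral reductive work-up cleaves both terminal alkenes in one operation (isopropenyl to the acetyl ketone, allyl to the aldehyde) while sparing the ketal and the electron-poor isoxazole, and the neutral conditions protect the β-ketal aldehyde from loss of methanol.

Step 7
Reactants: 12 3-{3-acetyl-5-[(2R)-butan-2-yl]-1,2-oxazol-4-yl}-3,3-dimethoxypropanal
Product: 13 (7R)-3-[(2R)-butan-2-yl]-7-hydroxy-4,4-dimethoxy-7-methyl-4,5-dihydro-2,1-benzisoxazol-6(7H)-one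
Conditions: (5aR,10bS)-2-(pentafluorophenyl)-5a,10b-dihydro-4H,6H-indeno[2,1-b][1,2,4]triazolo[4,3-d][1,4]oxazin-2-ium tetrafluoroborate (15 mol%), Et3N (15 mol%), toluene, 0.05 M, rt
Reagents that add atoms: none
Why: The triazolylidene adds to the aldehyde carbon C1', proton transfer gives the hydroxy-enamine (acyl anion equivalent), its carbon attacks the acetyl carbonyl C6', and collapse of the adduct releases the carbene and the α-hydroxy ketone. The closest known reaction type is the chiral triazolium-catalysed intramolecular crossed aldehyde–ketone benzoin cyclisation, which includes heteroaryl ketones tethered through an isoxazole. Ring B is closed in the 6-exo-trig mode by the new C1'–C6' bond. The C6' stereocentre is set by the catalyst, whose aminoindanol-fused pocket exposes one face of the ketone to the bound acyl anion, while the remote sec-butyl centre should have no influence. The step needs benzoin closure to outrun aldol closure from C2' (five-membered ring) and β-loss of methanol; this is secured by a catalytic amount of weak amine base, by the preference of the carbene for the aldehyde, and by the isoxazole, which holds the two carbonyl arms cis and rigid and activates the acetyl group as an electron-poor heteroaryl ketone. The heterocycle also masks the C4'/C5' acyl enaminone, and the gem-dimethoxy carbon is the latent C3' methoxy enone.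

Step 8
Reactants: 13 (7R)-3-[(2R)-butan-2-yl]-7-hydroxy-4,4-dimethoxy-7-methyl-4,5-dihydro-2,1-benzisoxazol-6(7H)-one
Product: 14 (7R)-3-[(2R)-butan-2-yl]-7-hydroxy-4-methoxy-7-methyl-2,1-benzisoxazol-6(7H)-one
Conditions: TsOH (anhydrous, cat.), toluene, 4 Å molecular sieves, 60 °C
Reagents that add atoms: none
Why: Acid-catalysed β-elimination of methanol from the β-keto ketal gives the vinylogous ester regiospecifically (C3' keeps its methoxy group, C1' stays the ketone), and the quaternary C6' cannot epimerise.

Step 9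
Reactants: 14 (7R)-3-[(2R)-butan-2-yl]-7-hydroxy-4-methoxy-7-methyl-2,1-benzisoxazol-6(7H)-one
Product: 15 (6R)-5-amino-6-hydroxy-3-methoxy-6-methyl-4-[(2R)-2-methylbutanoyl]cyclohexa-2,4-dien-1-one
Conditions: Mo(CO)6, MeCN/H2O, 80 °C
Reagents that add atoms: none
Why: Reductive cleavage of the isoxazole N–O bond by zerovalent molybdenum with water as proton source should unmask the cis β-amino enone under neutral conditions, without touching the enone, the α-ketol or the α-stereocentre of the new acyl group.

Step 10
Reactants: 15 (6R)-5-amino-6-hydroxy-3-methoxy-6-methyl-4-[(2R)-2-methylbutanoyl]cyclohexa-2,4-dien-1-one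
Product: 16 (6R)-5-amino-2-[(dimethylamino)methyl]-6-hydroxy-3-methoxy-6-methyl-4-[(2R)-2-methylbutanoyl]cyclohexa-2,4-dien-1-one
Conditions: CH2=NMe2+ I−, CH2Cl2, rt; aq. NaHCO3
Reagents that add atoms: dimethylmethylideneammonium iodide, C[N+](C)=C.[I-]
Why: Mannich aminomethylation at C2', the only unsubstituted nucleophilic carbon of the push–pull dienaminone (α to C1'=O, β to the C3' methoxy group, vinylogous to the C5' amine); aminomethylation on nitrogen is reversible and should funnel to the C-adduct.

Step 11
Reactants: 17 (S)-lactic acid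
Product: 18 (2S,5S)-2-tert-butyl-5-methyl-1,3-dioxolan-4-one
Conditions: tBuCHO, TsOH (cat.), pentane, reflux, water separator; crystallise at −78 °C
Reagents that add atoms: pivalaldehyde, CC(C)(C)C=O
Why: Acid-catalysed acetalisation of the α-hydroxy acid under equilibrating conditions favours the cis isomer, in which the lactate centre controls the new acetal centre, and crystallisation should give it pure.

Step 12
Reactants: 19 methyl 3-oxopentanoate
Product: 20 methyl (2E)-3-methoxypent-2-enoate
Conditions: HC(OMe)3, H2SO4 (cat.), rt; then distil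
Reagents that add atoms: trimethyl orthoformate, COC(OC)OC
Why: Acid-catalysed ketalisation of the β-keto ester and thermal loss of methanol give the conjugated β-methoxy enoate as its thermodynamically preferred E isomer, which fixes the later ring A methoxy group at C4.

Step 13
Reactants: 20 methyl (2E)-3-methoxypent-2-enoate
Product: 21 (2E)-3-methoxypent-2-enoic acid
Conditions: LiOH·H2O, THF/H2O, 40 °C; then aq. HCl to pH 4, 0 °C
Reagents that add atoms: lithium hydroxide, [Li+].[OH-]
Why: Saponification of the ester, with cold and brief acidification so that the enol ether is not hydrolysed.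

Step 14
Reactants: 21 (2E)-3-methoxypent-2-enoic acid; 18 (2S,5S)-2-tert-butyl-5-methyl-1,3-dioxolan-4-one
Product: 24 (2S,5R)-2-tert-butyl-5-[(2E)-3-methoxypent-2-enoyl]-5-methyl-1,3-dioxolan-4-one, via acid chloride 22 (not isolated), via lithium enolate 23 (not isolated)
Conditions: 21, (COCl)2, DMF (cat.), CH2Cl2, 0 °C → rt, evaporate; 18, LiN(iPr)2, THF, −78 °C; enolate added to 22, THF, −78 °C
Reagents that add atoms: none
Why: Claisen-type C-acylation of the dioxolanone lithium enolate, in which the acid chloride enters anti to the tert-butyl group (self-regeneration of the stereocentre), so the new quaternary carbon keeps the lactate configuration and becomes C1 of ring A with the acyl carbon as C2.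

Step 15
Reactants: 24 (2S,5R)-2-tert-butyl-5-[(2E)-3-methoxypent-2-enoyl]-5-methyl-1,3-dioxolan-4-one
Product: 25 (6R)-5,6-dihydroxy-3-methoxy-2,6-dimethylcyclohexa-2,4-dien-1-one
Conditions: KN(SiMe3)2 (1.2 equiv.), THF, −78 °C → rt; aq. HCl
Reagents that add atoms: none
Why: Vinylogous Dieckmann condensation: γ-deprotonation of the β-methoxy enone gives a dienolate whose γ-carbon (C5) acylates the acylal carbonyl (C6) in a six-membered closure, the released hemiacetal alkoxide expels pivalaldehyde to free the tertiary alcohol, warming lets the loose potassium dienolate reach the cisoid geometry, and the stabilised vinylogous acid anion drives the reaction while C1 is untouched.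

Step 16
Reactants: 25 (6R)-5,6-dihydroxy-3-methoxy-2,6-dimethylcyclohexa-2,4-dien-1-one; 3 (R)-2-methylbutanoic acid
Product: 27 (1R)-2-hydroxy-4-methoxy-1,5-dimethyl-6-oxocyclohexa-2,4-dien-1-yl (2R)-2-methylbutanoate, via bis-ester 26 (not isolated)
Conditions: 3 (2.5 equiv.), DCC, DMAP (cat.), CH2Cl2, 0 °C → rt; then MeOH, Et3N (cat.), 0 °C
Reagents that add atoms: none
Why: Steglich esterification acylates both the tertiary alcohol and the enol, and the enol ester, a vinylogous anhydride, is then cleaved selectively by methanol while the hindered tertiary ester remains.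

Step 17
Reactants: 16 (6R)-5-amino-2-[(dimethylamino)methyl]-6-hydroxy-3-methoxy-6-methyl-4-[(2R)-2-methylbutanoyl]cyclohexa-2,4-dien-1-one; 27 (1R)-2-hydroxy-4-methoxy-1,5-dimethyl-6-oxocyclohexa-2,4-dien-1-yl (2R)-2-methylbutanoate
Product: 31 gilluone B, via silyl dienol ether 28 (not isolated), via ammonium iodide 29 (not isolated), via aza-quinone methide 30 (not isolated)
Conditions: 16, MeI, MeCN, rt, evaporate; 27, tBuMe2SiOTf, 2,6-lutidine, CH2Cl2, −78 → 0 °C; combine, −20 °C → rt; aq. NaHCO3
Reagents that add atoms: none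
Why: Vinylogous Mukaiyama–Michael addition: the ammonium salt loses trimethylamine to the aza-quinone methide, whose methylene is attacked by C5 of the O2-silyl dienol ether (the diene terminus, where attack gives a doubly oxygen-stabilised allyl cation and, after loss of silicon, the C2 ketone), ring B regaining its dienaminone, and the new quaternary centre C5 is set by 1,3-induction from C1 with entry expected anti to the branched acyloxy group.

Compound list
1 | methacrolein (2-methylprop-2-enal) | CC(=C)C=O | starting material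
2 | (E)-2-methylprop-2-enal oxime | CC(=C)/C=N/O | intermediate
3 | (R)-2-methylbutanoic acid | CC[C@@H](C)C(=O)O | starting material
4 | 5-[(2R)-1-hydroxy-2-methylbutylidene]-2,2-dimethyl-1,3-dioxane-4,6-dione (acyl Meldrum's acid) | CC[C@@H](C)C(O)=C1C(=O)OC(C)(C)OC1=O | intermediate
5 | (4R)-N-methoxy-N,4-dimethyl-3-oxohexanamide | CC[C@@H](C)C(=O)CC(=O)N(C)OC | intermediate
6 | (Z)-N-hydroxy-2-methylprop-2-enimidoyl chloride | CC(=C)/C(Cl)=N/O | intermediate
7 | 2-methylprop-2-enenitrile oxide | CC(=C)C#[N+][O-] | intermediate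
8 | 5-[(2R)-butan-2-yl]-N-methoxy-N-methyl-3-(prop-1-en-2-yl)-1,2-oxazole-4-carboxamide | CC[C@@H](C)c1onc(C(C)=C)c1C(=O)N(C)OC | intermediate
9 | 1-{5-[(2R)-butan-2-yl]-3-(prop-1-en-2-yl)-1,2-oxazol-4-yl}but-3-en-1-one | CC[C@@H](C)c1onc(C(C)=C)c1C(=O)CC=C | intermediate
10 | 5-[(2R)-butan-2-yl]-4-(1,1-dimethoxybut-3-en-1-yl)-3-(prop-1-en-2-yl)-1,2-oxazole | CC[C@@H](C)c1onc(C(C)=C)c1C(OC)(OC)CC=C | intermediate
11 | 5-[(2R)-butan-2-yl]-4-[1,1-dimethoxy-2-(1,2,4-trioxolan-3-yl)ethyl]-3-(3-methyl-1,2,4-trioxolan-3-yl)-1,2-oxazole (bis-ozonide, mixture at the new centres) | CC[C@@H](C)c1onc(C2(C)OCOO2)c1C(OC)(OC)CC3OCOO3 | intermediate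
12 | 3-{3-acetyl-5-[(2R)-butan-2-yl]-1,2-oxazol-4-yl}-3,3-dimethoxypropanal | CC[C@@H](C)c1onc(C(C)=O)c1C(OC)(OC)CC=O | intermediate
13 | (7R)-3-[(2R)-butan-2-yl]-7-hydroxy-4,4-dimethoxy-7-methyl-4,5-dihydro-2,1-benzisoxazol-6(7H)-one | CC[C@@H](C)c1onc2c1C(OC)(OC)CC(=O)[C@]2(C)O | intermediate
14 | (7R)-3-[(2R)-butan-2-yl]-7-hydroxy-4-methoxy-7-methyl-2,1-benzisoxazol-6(7H)-one | CC[C@@H](C)c1onc2c1C(OC)=CC(=O)[C@]2(C)O | intermediate
15 | (6R)-5-amino-6-hydroxy-3-methoxy-6-methyl-4-[(2R)-2-methylbutanoyl]cyclohexa-2,4-dien-1-one | CC[C@@H](C)C(=O)C1=C(N)[C@@](C)(O)C(=O)C=C1OC | intermediate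
16 | (6R)-5-amino-2-[(dimethylamino)methyl]-6-hydroxy-3-methoxy-6-methyl-4-[(2R)-2-methylbutanoyl]cyclohexa-2,4-dien-1-one | CC[C@@H](C)C(=O)C1=C(N)[C@@](C)(O)C(=O)C(CN(C)C)=C1OC | intermediate
17 | (S)-lactic acid | C[C@H](O)C(=O)O | starting material
18 | (2S,5S)-2-tert-butyl-5-methyl-1,3-dioxolan-4-one | C[C@@H]1O[C@H](C(C)(C)C)OC1=O | intermediate
19 | methyl 3-oxopentanoate | CCC(=O)CC(=O)OC | starting material
20 | methyl (2E)-3-methoxypent-2-enoate | CC/C(OC)=C\C(=O)OC | intermediate
21 | (2E)-3-methoxypent-2-enoic acid | CC/C(OC)=C\C(=O)O | intermediate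
22 | (2E)-3-methoxypent-2-enoyl chloride | CC/C(OC)=C\C(=O)Cl | intermediate
23 | lithium (2S)-2-tert-butyl-5-methyl-1,3-dioxol-4-olate | [Li+].[O-]C1=C(C)O[C@H](C(C)(C)C)O1 | intermediate
24 | (2S,5R)-2-tert-butyl-5-[(2E)-3-methoxypent-2-enoyl]-5-methyl-1,3-dioxolan-4-one | C[C@]1(C(=O)/C=C(/OC)CC)O[C@H](C(C)(C)C)OC1=O | intermediate
25 | (6R)-5,6-dihydroxy-3-methoxy-2,6-dimethylcyclohexa-2,4-dien-1-one | C[C@@]1(O)C(O)=CC(OC)=C(C)C1=O | intermediate
26 | (1R)-4-methoxy-1,5-dimethyl-2-{[(2R)-2-methylbutanoyl]oxy}-6-oxocyclohexa-2,4-dien-1-yl (2R)-2-methylbutanoate | CC[C@@H](C)C(=O)O[C@]1(C)C(OC(=O)[C@H](C)CC)=CC(OC)=C(C)C1=O | intermediate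
27 | (1R)-2-hydroxy-4-methoxy-1,5-dimethyl-6-oxocyclohexa-2,4-dien-1-yl (2R)-2-methylbutanoate | CC[C@@H](C)C(=O)O[C@]1(C)C(O)=CC(OC)=C(C)C1=O | intermediate
28 | (1R)-2-[(tert-butyldimethylsilyl)oxy]-4-methoxy-1,5-dimethyl-6-oxocyclohexa-2,4-dien-1-yl (2R)-2-methylbutanoate | CC[C@@H](C)C(=O)O[C@]1(C)C(O[Si](C)(C)C(C)(C)C)=CC(OC)=C(C)C1=O | intermediate
29 | {(5R)-4-amino-5-hydroxy-2-methoxy-5-methyl-3-[(2R)-2-methylbutanoyl]-6-oxocyclohexa-1,3-dien-1-yl}-N,N,N-trimethylmethanaminium iodide | CC[C@@H](C)C(=O)C1=C(N)[C@@](C)(O)C(=O)C(C[N+](C)(C)C)=C1OC.[I-] | intermediate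
30 | (6R)-6-hydroxy-5-imino-3-methoxy-6-methyl-2-methylidene-4-[(2R)-2-methylbutanoyl]cyclohex-3-en-1-one | CC[C@@H](C)C(=O)C1=C(OC)C(=C)C(=O)[C@](C)(O)C1=N | intermediate
31 | gilluone B, (1R,5R)-5-{[(5R)-4-amino-5-hydroxy-2-methoxy-5-methyl-3-[(2R)-2-methylbutanoyl]-6-oxocyclohexa-1,3-dien-1-yl]methyl}-4-methoxy-1,5-dimethyl-2,6-dioxocyclohex-3-en-1-yl (2R)-2-methylbutanoate | CC[C@@H](C)C(=O)O[C@]1(C)C(=O)C=C(OC)[C@@](C)(CC2=C(OC)C(C(=O)[C@H](C)CC)=C(N)[C@@](C)(O)C2=O)C1=O | target

Total step count: 17.
Longest linear sequence: 10 steps (steps 2–10 and 17 from 3; equally steps 1, 3–10 and 17 from 1). The ring A branch (steps 12–16, with step 11 feeding step 14) joins at step 17.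

Steps most likely to fail

1. Step 17. The dienol ether may react through C3 instead of C5, the facial selectivity at C5 rests on 1,3-induction alone and may be poor, and the silyl group may be lost before the C–C bond forms. The fallback sets out from 27 and returns at 31; it blocks C3 and puts the face under catalyst control. N-Bromosuccinimide in CH2Cl2 at 0 °C should brominate the only vinylic CH of 27 to give the 3-bromo quinol ester F1. Its potassium enolate (K2CO3, toluene, solid–liquid phase transfer with an N-benzylcinchoninium or N-benzylcinchonidinium bromide, whichever pseudo-enantiomer matches) is alkylated by ammonium iodide 29 through the same elimination–addition, now necessarily at C5, to give the 3-bromo adduct F2. Reduction of the vinyl bromide with the zerovalent palladium complex Pd(PPh3)4, HCO2H and Et3N in DMF returns 31. Halogen blocking, asymmetric phase-transfer alkylation of cyclic β-dicarbonyl enolates and palladium-catalysed formate reduction of vinyl halides are established reaction types.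

2. Step 7. The enolisable aldehyde may lose methanol from the neighbouring ketal, the aldol closure to the five-membered ring may compete, or the enantioselectivity may be low. The fallback sets out from 9 and returns at 14; it replaces the dimethyl ketal by a 1,3-dioxolane, whose tethered alkoxide recloses after any β-elimination. Ketalisation of 9 with 1,2-bis(trimethylsilyloxy)ethane and Me3SiOTf gives the dioxolane diene F3. Ozonolysis as in step 6 gives the dioxolane keto-aldehyde F4. The same triazolium-catalysed benzoin closure gives the spiro-dioxolane ketol F5. TsOH and HC(OMe)3 in methanol then exchange the glycol for methanol and eliminate to the methoxy enone 14, regiospecifically because C1' remains a ketone throughout.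

3. Step 15. The dienolate may fail to reach the cisoid geometry needed for ring closure, or the base may open the dioxolanone. The fallback sets out from 24 and returns at 25; it closes the ring through a β-diketone dianion, whose delocalised enolate equilibrates freely, and installs the methyl ether afterwards. Dilute HCl in THF hydrolyses the enol ether of 24 to the β-diketone F6. LiN(iPr)2 (2.2 equiv.) forms the 1,3-dianion, whose terminal carbanion acylates the dioxolanone carbonyl and, after loss of pivalaldehyde, gives the trihydroxy dienone F7. Acid-catalysed enol etherification (MeOH, TsOH) at the least hindered, central carbonyl should then give 25, any regioisomeric ether being recycled by hydrolysis.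

Further compounds
F1 | step 17 | (1R)-3-bromo-2-hydroxy-4-methoxy-1,5-dimethyl-6-oxocyclohexa-2,4-dien-1-yl (2R)-2-methylbutanoate | CC[C@@H](C)C(=O)O[C@]1(C)C(O)=C(Br)C(OC)=C(C)C1=O
F2 | step 17 | 3-bromo derivative of 31 at ring A (all stereocentres as in 31) | CC[C@@H](C)C(=O)O[C@]1(C)C(=O)C(Br)=C(OC)[C@@](C)(CC2=C(OC)C(C(=O)[C@H](C)CC)=C(N)[C@@](C)(O)C2=O)C1=O
F3 | step 7 | 5-[(2R)-butan-2-yl]-4-[2-(prop-2-en-1-yl)-1,3-dioxolan-2-yl]-3-(prop-1-en-2-yl)-1,2-oxazole | CC[C@@H](C)c1onc(C(C)=C)c1C2(CC=C)OCCO2
F4 | step 7 | 2-{2-[3-acetyl-5-((2R)-butan-2-yl)-1,2-oxazol-4-yl]-1,3-dioxolan-2-yl}acetaldehyde | CC[C@@H](C)c1onc(C(C)=O)c1C2(CC=O)OCCO2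
F5 | step 7 | (7'R)-3'-[(2R)-butan-2-yl]-7'-hydroxy-7'-methyl-5',7'-dihydro-6'H-spiro[1,3-dioxolane-2,4'-[2,1]benzisoxazol]-6'-one | CC[C@@H](C)c1onc2c1C3(OCCO3)CC(=O)[C@]2(C)O
F6 | step 15 | (2S,5R)-2-tert-butyl-5-methyl-5-(3-oxopentanoyl)-1,3-dioxolan-4-one | C[C@]1(C(=O)CC(=O)CC)O[C@H](C(C)(C)C)OC1=O
F7 | step 15 | (6R)-3,5,6-trihydroxy-2,6-dimethylcyclohexa-2,4-dien-1-one | C[C@@]1(O)C(O)=CC(O)=C(C)C1=O
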